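**Plan**

- Retrosynthesis: the three phenols are unmasked last (MOM ethers). Ring C is then cut at C3–C4, and the hydrogen on C2 is returned to a formyl group, which gives an aldehyde carrying an aryl 1-arylvinyl ether. The C2=C3 double bond is cut back to an aryl ester (methylenation), the ester to an A-ring phenol and a B-ring acid, and the C8 prenyl group to an O-(1,1-dimethylallyl) ether by a retro-Claisen step.
- Forward: ring A (2,4,6-trimethoxybenzaldehyde) and ring B (methyl 3,4-dihydroxybenzoate) are bought. They are joined through O1–C2 as an ester, the ester C=O is turned into C2=C3, and ring C is closed last by intramolecular hydroacylation.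
- Enabling feature: C4 is an aryl ketone carbon on ring A (at C4a) whose ortho neighbour C8a carries the ring oxygen O1, and the only stereocentre C2 bears one hydrogen beside the C3 methylene. C4–C3 and C2–H are therefore exactly the two bonds made when a formyl C–H adds across the C2=C3 double bond of an aryl 1-arylvinyl ether.
- Stereochemistry: the single stereocentre (2S) arises in the ring closure from an achiral precursor, by enantioface-selective hydride delivery under a chiral bisphosphine–rhodium catalyst. Afterwards it meets only mild acid.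

Key step: step 11

Remark: the target is taken as the (2S)-flavanone that the SMILES encodes. Which antipode of the bisphosphine gives this sense in step 11 cannot be predicted with confidence; the DTBM-SEGPHOS antipode that furnishes it in a test run is the one used.

**Route**

Step 1
Reactants: 1 methyl 3,4-dihydroxybenzoate
Product: 2 methyl 3,4-bis(methoxymethoxy)benzoate
Conditions: MOMCl, i-Pr2NEt, CH2Cl2, 0 °C to rt
Reagents that add atoms: chloromethyl methyl ether, COCCl
Why: Williamson-type O-alkylation of both catechol hydroxyls by the reactive alpha-chloro ether under amine base (MOM protection) should proceed without touching the ester.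

Step 2
Reactants: 2 methyl 3,4-bis(methoxymethoxy)benzoate
Product: 3 3,4-bis(methoxymethoxy)benzoic acid
Conditions: LiOH·H2O, THF/MeOH/H2O, rt; then 1 M HCl to pH 4, 0 °C
Reagents that add atoms: lithium hydroxide, [Li+].[OH-]
Why: Ester saponification; the MOM acetals are stable to base and should survive the brief cold acidification.

Step 3
Reactants: 4 2-methylbut-3-en-2-ol
Product: 6 tert-butyl (2-methylbut-3-en-2-yl) carbonate, via lithium 2-methylbut-3-en-2-olate 5 (not isolated)
Conditions: n-BuLi, THF, −78 °C; then Boc2O, −78 °C to rt; H2O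
Reagents that add atoms: di-tert-butyl dicarbonate, CC(C)(C)OC(=O)OC(=O)OC(C)(C)C
Why: O-acylation of a tertiary lithium alkoxide by the dicarbonate gives the mixed carbonate that serves as the 1,1-dimethylallyl donor.

Step 4
Reactants: 7 2,4,6-trimethoxybenzaldehyde
Product: 8 2,6-dihydroxy-4-methoxybenzaldehyde
Conditions: AlCl3 (5 equiv), CH2Cl2, 0 to 40 °C; then cold 1 M HCl
Reagents that add atoms: none
Why: Chelation-controlled Lewis-acid ether cleavage: AlCl3 held between the formyl oxygen and each ortho methoxy oxygen delivers chloride to those two methyl groups only, so the para methoxy group (the future 7-OMe) should remain.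

Step 5
Reactants: 8 2,6-dihydroxy-4-methoxybenzaldehyde; 6 tert-butyl (2-methylbut-3-en-2-yl) carbonate
Product: 9 2-hydroxy-4-methoxy-6-[(2-methylbut-3-en-2-yl)oxy]benzaldehyde
Conditions: Pd(PPh3)4 (2 mol%), 6 (1.05 equiv), THF, 0 °C
Reagents that add atoms: none
Why: Tsuji–Trost O-allylation: decarboxylative ionisation of 6 on zerovalent palladium gives a 1,1-dimethylallyl palladium cation that the phenoxide should attack at the more substituted terminus (kinetic branched ether); 8 is symmetric, and the second hydroxyl, hydrogen-bonded to the formyl group, should resist a second allylation.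

Step 6
Reactants: 9 2-hydroxy-4-methoxy-6-[(2-methylbut-3-en-2-yl)oxy]benzaldehyde
Product: 11 4-methoxy-2-(methoxymethoxy)-6-[(2-methylbut-3-en-2-yl)oxy]benzaldehyde, via sodium phenoxide 10 (not isolated)
Conditions: NaH, DMF, 0 °C; then MOMCl, 0 °C to rt
Reagents that add atoms: chloromethyl methyl ether, COCCl
Why: Williamson etherification of the chelated phenol after full deprotonation; the non-enolisable aldehyde and the tert-allyl ether should tolerate the cold basic conditions.

Step 7
Reactants: 11 4-methoxy-2-(methoxymethoxy)-6-[(2-methylbut-3-en-2-yl)oxy]benzaldehyde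
Product: 13 2-hydroxy-4-methoxy-6-(methoxymethoxy)-3-(3-methylbut-2-en-1-yl)benzaldehyde, via ortho-dienone 12 (not isolated)
Conditions: toluene, 110 °C (sealed tube), BHT (trace)
Reagents that add atoms: none
Why: Aromatic Claisen rearrangement ([3,3]-sigmatropic shift, then tautomerisation): the only ortho position bearing hydrogen lies between the ether oxygen and the methoxy group, so the allyl unit should arrive there with allylic inversion as a prenyl group, and the hydroxyl set free next to it is the one that becomes O1.

Step 8
Reactants: 13 2-hydroxy-4-methoxy-6-(methoxymethoxy)-3-(3-methylbut-2-en-1-yl)benzaldehyde; 3 3,4-bis(methoxymethoxy)benzoic acid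
Product: 14 2-formyl-5-methoxy-3-(methoxymethoxy)-6-(3-methylbut-2-en-1-yl)phenyl 3,4-bis(methoxymethoxy)benzoate
Conditions: DCC, DMAP (cat.), CH2Cl2, 0 °C to rt
Reagents that add atoms: none
Why: Steglich esterification; acyl transfer through the acylpyridinium ion should acylate even this flanked, hydrogen-bonded phenol and joins O1 to the future C2.

Step 9
Reactants: 14 2-formyl-5-methoxy-3-(methoxymethoxy)-6-(3-methylbut-2-en-1-yl)phenyl 3,4-bis(methoxymethoxy)benzoate
Product: 15 2-(dimethoxymethyl)-5-methoxy-3-(methoxymethoxy)-6-(3-methylbut-2-en-1-yl)phenyl 3,4-bis(methoxymethoxy)benzoate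
Conditions: HC(OMe)3, MeOH, PPTS (cat.), CH2Cl2, rt; Et3N quench; used crude
Reagents that add atoms: trimethyl orthoformate, COC(OC)OC; methanol, CO
Why: Acid-catalysed acetalisation driven by the orthoformate masks the formyl group against the titanium carbene of the next step; the weak acid at room temperature should leave the MOM ethers and the aryl ester intact.

Step 10
Reactants: 15 2-(dimethoxymethyl)-5-methoxy-3-(methoxymethoxy)-6-(3-methylbut-2-en-1-yl)phenyl 3,4-bis(methoxymethoxy)benzoate
Product: 17 2-({1-[3,4-bis(methoxymethoxy)phenyl]ethenyl}oxy)-4-methoxy-6-(methoxymethoxy)-3-(3-methylbut-2-en-1-yl)benzaldehyde, via acetal vinyl ether 16 (not isolated)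
Conditions: Cp2TiMe2 (3 equiv), toluene/THF, 65 °C, dark; then THF/aq. NaOAc–AcOH buffer (pH 4.5), 0 °C
Reagents that add atoms: dimethyltitanocene, C[Ti+2]C.c1cc[cH-]c1.c1cc[cH-]c1; water, O
Why: Petasis methylenation (Cp2Ti=CH2 formed thermally, oxatitanacyclobutane, loss of titanocene oxide) turns the ester C=O into the C2=C3 double bond, and the acetal of this trioxygenated benzaldehyde should ionise far faster than the aryl vinyl ether is protonated at carbon, so the buffer frees only the aldehyde.

Step 11
Reactants: 17 2-({1-[3,4-bis(methoxymethoxy)phenyl]ethenyl}oxy)-4-methoxy-6-(methoxymethoxy)-3-(3-methylbut-2-en-1-yl)benzaldehyde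
Product: 18 (2S)-2-[3,4-bis(methoxymethoxy)phenyl]-7-methoxy-5-(methoxymethoxy)-8-(3-methylbut-2-en-1-yl)-2,3-dihydro-4H-chromen-4-one
Conditions: [Rh(nbd)2]BF4 (5 mol%), DTBM-SEGPHOS (5.5 mol%, antipode giving the (2S) product), H2 then Ar, ClCH2CH2Cl, 40 °C
Reagents that add atoms: none
Why: Proposed new method: the formyl C–H bond of 17 should add oxidatively to cationic monovalent rhodium, the rhodium hydride should then add across the tethered vinyl ether with hydrogen going to the disubstituted carbon C2 and rhodium to the unsubstituted CH2 (C3), and C–C reductive elimination should join C3 to the acyl carbon C4. The closest known reactions are the rhodium–bisphosphine-catalysed enantioselective intramolecular hydroacylations of 1,1-disubstituted alkenes (4-substituted pent-4-enals to 3-substituted cyclopentanones, ether-tethered aryl aldehydes to seven-membered ketones) and the endo-selective six-ring closures of ortho-allylbenzaldehydes; an aryl 1-arylvinyl ether as the alkene and a chroman-4-one as the product have not been shown. Ring C closes in a 6-endo-trig mode through a seven-membered acyl–alkyl rhodacycle. The new stereocentre C2 is set by hydride delivery to the Re face of C2, and that face is chosen by the chiral bisphosphine (catalyst control). The step needs endo over 5-exo regioselectivity, which the 1,1-disubstitution should secure because the exo path requires a tertiary alkylrhodium and a reductive elimination that builds a quaternary centre and can revert by beta-hydride elimination. It also needs freedom from alkene isomerisation and from side-chain participation, secured by the lack of allylic hydrogens on the vinyl ether and by the prenyl group being trisubstituted and meta to the formyl group, while the two ortho oxygen substituents flanking the acyl group should hold back decarbonylation.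

Step 12
Reactants: 18 (2S)-2-[3,4-bis(methoxymethoxy)phenyl]-7-methoxy-5-(methoxymethoxy)-8-(3-methylbut-2-en-1-yl)-2,3-dihydro-4H-chromen-4-one
Product: 19 (2S)-2-(3,4-dihydroxyphenyl)-5-hydroxy-7-methoxy-8-(3-methylbut-2-en-1-yl)-2,3-dihydro-4H-chromen-4-one
Conditions: conc. aq. HCl (few equiv), MeOH, rt
Reagents that add atoms: none
Why: Acid-catalysed cleavage of the three MOM acetals; the prenyl group is flanked by the 7-methoxy group and O1, so no chroman can form, and mild acid avoids the base-induced ring opening that would racemise a 5-hydroxyflavanone.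

**Compound list**

1 | methyl 3,4-dihydroxybenzoate | COC(=O)c1ccc(O)c(O)c1 | starting material
2 | methyl 3,4-bis(methoxymethoxy)benzoate | COCOc1ccc(C(=O)OC)cc1OCOC | intermediate
3 | 3,4-bis(methoxymethoxy)benzoic acid | COCOc1ccc(C(=O)O)cc1OCOC | intermediate
4 | 2-methylbut-3-en-2-ol | CC(C)(O)C=C | starting material
5 | lithium 2-methylbut-3-en-2-olate | [Li+].[O-]C(C)(C)C=C | intermediate
6 | tert-butyl (2-methylbut-3-en-2-yl) carbonate | CC(C)(C)OC(=O)OC(C)(C)C=C | intermediate
7 | 2,4,6-trimethoxybenzaldehyde | COc1cc(OC)c(C=O)c(OC)c1 | starting material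
8 | 2,6-dihydroxy-4-methoxybenzaldehyde | COc1cc(O)c(C=O)c(O)c1 | intermediate
9 | 2-hydroxy-4-methoxy-6-[(2-methylbut-3-en-2-yl)oxy]benzaldehyde | COc1cc(O)c(C=O)c(OC(C)(C)C=C)c1 | intermediate
10 | sodium 2-formyl-5-methoxy-3-[(2-methylbut-3-en-2-yl)oxy]phenolate | [Na+].COc1cc([O-])c(C=O)c(OC(C)(C)C=C)c1 | intermediate
11 | 4-methoxy-2-(methoxymethoxy)-6-[(2-methylbut-3-en-2-yl)oxy]benzaldehyde | COCOc1cc(OC)cc(OC(C)(C)C=C)c1C=O | intermediate
12 | 4-methoxy-2-(methoxymethoxy)-5-(3-methylbut-2-en-1-yl)-6-oxocyclohexa-1,3-diene-1-carbaldehyde (racemic, transient) | COCOC1=C(C=O)C(=O)C(CC=C(C)C)C(OC)=C1 | intermediate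
13 | 2-hydroxy-4-methoxy-6-(methoxymethoxy)-3-(3-methylbut-2-en-1-yl)benzaldehyde | COCOc1cc(OC)c(CC=C(C)C)c(O)c1C=O | intermediate
14 | 2-formyl-5-methoxy-3-(methoxymethoxy)-6-(3-methylbut-2-en-1-yl)phenyl 3,4-bis(methoxymethoxy)benzoate | COCOc1cc(OC)c(CC=C(C)C)c(OC(=O)c2ccc(OCOC)c(OCOC)c2)c1C=O | intermediate
15 | 2-(dimethoxymethyl)-5-methoxy-3-(methoxymethoxy)-6-(3-methylbut-2-en-1-yl)phenyl 3,4-bis(methoxymethoxy)benzoate | COCOc1cc(OC)c(CC=C(C)C)c(OC(=O)c2ccc(OCOC)c(OCOC)c2)c1C(OC)OC | intermediate
16 | 4-{1-[2-(dimethoxymethyl)-5-methoxy-3-(methoxymethoxy)-6-(3-methylbut-2-en-1-yl)phenoxy]ethenyl}-1,2-bis(methoxymethoxy)benzene | COCOc1cc(OC)c(CC=C(C)C)c(OC(=C)c2ccc(OCOC)c(OCOC)c2)c1C(OC)OC | intermediate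
17 | 2-({1-[3,4-bis(methoxymethoxy)phenyl]ethenyl}oxy)-4-methoxy-6-(methoxymethoxy)-3-(3-methylbut-2-en-1-yl)benzaldehyde | COCOc1cc(OC)c(CC=C(C)C)c(OC(=C)c2ccc(OCOC)c(OCOC)c2)c1C=O | intermediate
18 | (2S)-2-[3,4-bis(methoxymethoxy)phenyl]-7-methoxy-5-(methoxymethoxy)-8-(3-methylbut-2-en-1-yl)-2,3-dihydro-4H-chromen-4-one | COc1cc(OCOC)c2c(c1CC=C(C)C)O[C@H](c1ccc(OCOC)c(OCOC)c1)CC2=O | intermediate
19 | (2S)-2-(3,4-dihydroxyphenyl)-5-hydroxy-7-methoxy-8-(3-methylbut-2-en-1-yl)-2,3-dihydro-4H-chromen-4-one | COc1cc(O)c2c(c1CC=C(C)C)O[C@H](c1ccc(O)c(O)c1)CC2=O | target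

**Step count and risks**

Total step count: 12. Longest linear sequence: 9 steps (7 to 19, steps 4 to 12); acid 3 (steps 1 and 2) and carbonate 6 (step 3) are side branches.

Steps most likely to fail:

1. Step 11 (bears the label). The rhodium-bound acyl group may lose CO, the alkylrhodium stage may expel the aryloxide in the beta position, the cationic metal may merely act as a Lewis acid on the vinyl ether, or the enantioface selectivity may be poor. Fallback, known chemistry, setting out from 13 and coming back at 18: commercial 2-chloro-1-(3,4-dihydroxyphenyl)ethan-1-one is protected (MOMCl, i-Pr2NEt) to 2-chloro-1-[3,4-bis(methoxymethoxy)phenyl]ethan-1-one F1. Asymmetric transfer hydrogenation (RuCl(p-cymene)[(R,R)-TsDPEN], HCO2H/Et3N) should give (S)-2-chloro-1-[3,4-bis(methoxymethoxy)phenyl]ethan-1-ol F2. A Mitsunobu reaction of F2 with phenol 13 (PPh3, DIAD, toluene, 0 °C) should give, with inversion, 2-{(1R)-2-chloro-1-[3,4-bis(methoxymethoxy)phenyl]ethoxy}-4-methoxy-6-(methoxymethoxy)-3-(3-methylbut-2-en-1-yl)benzaldehyde F3. A carbene catalyst (3-benzyl-5-(2-hydroxyethyl)-4-methylthiazolium chloride, DBU, NaI) then converts the formyl group into its Breslow intermediate, which displaces the halide at the primary carbon in an intramolecular SN2 reaction (umpolung alkylation). This closes the same C3–C4 bond with the stereocentre already in place and gives 18.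

2. Step 10. Methylenation of the doubly ortho-substituted aryl ester may be slow, the acetal may be lost early so that the formyl group is methylenated, or the vinyl ether may hydrolyse during unmasking. Fallback, setting out from 13 and coming back at 17: commercial 1-(3,4-dihydroxyphenyl)ethan-1-one is protected (MOMCl, i-Pr2NEt) to 1-[3,4-bis(methoxymethoxy)phenyl]ethan-1-one F4 and converted (KHMDS, PhNTf2, THF, −78 °C) into 1-[3,4-bis(methoxymethoxy)phenyl]ethenyl trifluoromethanesulfonate F5. Palladium-catalysed C–O coupling of F5 with phenol 13 (Pd2(dba)3, t-BuXPhos, K3PO4, toluene, 80 °C) should give 17 directly, so that ester 14, acetal 15 and the titanium reagent are not needed.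

3. Step 5. A second allylation at the other phenol, C-allylation of the electron-rich ring, or isomerisation of the branched ether to the linear prenyl ether may compete. Fallback, setting out from 8 and coming back at 9: 8 is O-alkylated with 3-chloro-3-methylbut-1-yne (DBU, CuCl2 cat., MeCN, 0 °C) to 2-hydroxy-4-methoxy-6-[(2-methylbut-3-yn-2-yl)oxy]benzaldehyde F6. Semihydrogenation of the alkyne (H2, Pd/CaCO3 poisoned with Pb(OAc)2, quinoline, EtOAc) should then give 9.

Further compounds
F1 | step 11 | 2-chloro-1-[3,4-bis(methoxymethoxy)phenyl]ethan-1-one | COCOc1ccc(C(=O)CCl)cc1OCOC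
F2 | step 11 | (S)-2-chloro-1-[3,4-bis(methoxymethoxy)phenyl]ethan-1-ol | COCOc1ccc([C@H](O)CCl)cc1OCOC
F3 | step 11 | 2-{(1R)-2-chloro-1-[3,4-bis(methoxymethoxy)phenyl]ethoxy}-4-methoxy-6-(methoxymethoxy)-3-(3-methylbut-2-en-1-yl)benzaldehyde | O=Cc1c(O[C@@H](CCl)c2ccc(OCOC)c(OCOC)c2)c(CC=C(C)C)c(OC)cc1OCOC
F4 | step 10 | 1-[3,4-bis(methoxymethoxy)phenyl]ethan-1-one | CC(=O)c1ccc(OCOC)c(OCOC)c1
F5 | step 10 | 1-[3,4-bis(methoxymethoxy)phenyl]ethenyl trifluoromethanesulfonate | C=C(OS(=O)(=O)C(F)(F)F)c1ccc(OCOC)c(OCOC)c1
F6 | step 5 | 2-hydroxy-4-methoxy-6-[(2-methylbut-3-yn-2-yl)oxy]benzaldehyde | COc1cc(O)c(C=O)c(OC(C)(C)C#C)c1
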